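**Plan**

1. Retrosynthesis: after removal of three silyl groups, ring C is cut at C-2–C-3 and C-4–C-4a together. This releases C-3/C-4 as a ketene acetal and leaves an O-aryl O-pivaloyl acetal of the ring-B aldehyde. The acetal C–O(aryl) bond and then the aryl–C-1'' bond are cut, giving a 4-bromo-3,5-disilyloxyphenol, (S)-citronellal and 4-hydroxybenzaldehyde.
2. Forward: ring A is bought as 2-bromoresorcinol and receives its third oxygen by C–H borylation/oxidation. The C10 chain is joined by palladium–carbene coupling, and the phenol is tied to the ring-B carbon as a mixed acetal. Ring C is closed last by a catalytic enantioselective cationic [4+2] annulation with 1,1-diethoxyethene, followed by global desilylation.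
3. Enabling feature: ring A is a phloroglucinol ring whose side chain (C-6) stands para to the ring oxygen O-1. The aryloxy precursor therefore has a local mirror plane through O-1/C-8a and C-6, so C-4a and C-8 are identical and each is ortho/para to three oxygen atoms. C-2 is an acetal-level carbon between O-1 and the 4-oxyphenyl ring B. An O-aryl oxocarbenium ion (2-oxadiene O-1=C-2 / C-8a=C-4a) can thus take up a ketene unit across C-2 and C-4a with no 6- versus 8-substitution problem.
4. Stereochemistry: C-3'' (S) comes from (S)-citronellal and is never touched. The (E)-alkene comes from syn β-hydride elimination in the carbene coupling. C-2 (S) is set by the chiral counter-anion in the annulation and kept by avoiding base afterwards.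

Key step: step 8

Remark (assumption): the sense of induction of the chiral acid in step 8 cannot be assigned in advance for this new ion pair, so the (R)-catalyst is written and its mirror image is to be used if a first run shows the (2R) series to predominate; the acetal carbon of 10 and 11 is stereorandom, becomes planar in step 8 and is left undefined.

**Step 1**
Reactants: 1 2-bromobenzene-1,3-diol (2-bromoresorcinol)
Product: 2 2-bromo-1,3-bis[(triisopropylsilyl)oxy]benzene
Conditions: TIPSOTf (2.3 equiv), 2,6-lutidine (3 equiv), CH2Cl2, 0 °C → rt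
Reagents that add atoms: triisopropylsilyl trifluoromethanesulfonate, CC(C)[Si](OS(=O)(=O)C(F)(F)F)(C(C)C)C(C)C
Why: Silyl ether formation with the silyl triflate/hindered base pair should silylate both phenols despite the flanking bromine.

**Step 2**
Reactants: 2 2-bromo-1,3-bis[(triisopropylsilyl)oxy]benzene
Product: 4 4-bromo-3,5-bis[(triisopropylsilyl)oxy]phenol, via aryl pinacol boronate 3 (not isolated)
Conditions: [Ir(OMe)(cod)]2 (1.5 mol %), 4,4'-di-tert-butyl-2,2'-bipyridine (3 mol %), B2pin2 (1.0 equiv), cyclohexane, 80 °C; then KHSO5 (as 2KHSO5·KHSO4·K2SO4), acetone/H2O, 0 °C → rt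
Reagents that add atoms: potassium peroxymonosulfate, [K+].[O-]S(=O)(=O)OO (phenol oxygen); bis(pinacolato)diboron, CC1(C)OB(B2OC(C)(C)C(C)(C)O2)OC1(C)C (boryl group of 3 only)
Why: Iridium-catalysed aromatic C–H borylation is sterically controlled and should occur only at C-5, the one C–H without an ortho substituent, and peroxymonosulfate oxidation of the C–B bond then gives the phenol in the same flask (one-pot borylation/oxidation) with the C–Br bond and silyl ethers intact.

**Step 3**
Reactants: 5 (3S)-3,7-dimethyloct-6-enal ((S)-citronellal)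
Product: 6 N'-[(1E,3S)-3,7-dimethyloct-6-en-1-ylidene]-4-methylbenzenesulfonohydrazide
Conditions: TsNHNH2 (1.0 equiv), MeOH, rt
Reagents that add atoms: 4-methylbenzenesulfonohydrazide, Cc1ccc(cc1)S(=O)(=O)NN
Why: Hydrazone formation under neutral conditions should leave C-3 and the trisubstituted alkene untouched.

**Step 4**
Reactants: 4 4-bromo-3,5-bis[(triisopropylsilyl)oxy]phenol; 6 N'-[(1E,3S)-3,7-dimethyloct-6-en-1-ylidene]-4-methylbenzenesulfonohydrazide (1.3 equiv)
Product: 7 4-[(1E,3S)-3,7-dimethylocta-1,6-dien-1-yl]-3,5-bis[(triisopropylsilyl)oxy]phenol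
Conditions: Pd2(dba)3 (2.5 mol %), XPhos (10 mol %), LiOtBu (3.5 equiv), 1,4-dioxane, 90 °C
Reagents that add atoms: none
Why: In this palladium-catalysed cross-coupling of an aryl bromide with an aldehyde N-tosylhydrazone (Barluenga coupling) the base releases the diazoalkane, the arylpalladium bromide forms a carbene, the aryl group migrates to the carbene carbon and syn β-hydride elimination from C-2'' should give the conjugated (E)-alkene, while C-3'' takes no part and the phenol is carried as its lithium phenoxide.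

**Step 5**
Reactants: 8 4-hydroxybenzaldehyde
Product: 9 4-[(triisopropylsilyl)oxy]benzaldehyde
Conditions: TIPSCl (1.1 equiv), imidazole (2 equiv), DMF, rt
Reagents that add atoms: triisopropylsilyl chloride, CC(C)[Si](Cl)(C(C)C)C(C)C
Why: Standard silyl ether formation gives a phenol protecting group that survives the later acid-mediated steps and is removed together with the others at the end.

**Step 6**
Reactants: 9 4-[(triisopropylsilyl)oxy]benzaldehyde
Product: 10 chloro{4-[(triisopropylsilyl)oxy]phenyl}methyl 2,2-dimethylpropanoate (racemic)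
Conditions: PivCl (1.1 equiv), ZnCl2 (2 mol %), CH2Cl2, −10 °C → rt; volatiles removed, used crude
Reagents that add atoms: pivaloyl chloride, CC(C)(C)C(=O)Cl
Why: ZnCl2-catalysed addition of an acyl chloride across the aldehyde C=O is the usual α-chloroalkyl ester synthesis, and the new centre is racemic and later becomes planar.

**Step 7**
Reactants: 7 4-[(1E,3S)-3,7-dimethylocta-1,6-dien-1-yl]-3,5-bis[(triisopropylsilyl)oxy]phenol; 10 chloro{4-[(triisopropylsilyl)oxy]phenyl}methyl 2,2-dimethylpropanoate (1.3 equiv)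
Product: 11 {4-[(1E,3S)-3,7-dimethylocta-1,6-dien-1-yl]-3,5-bis[(triisopropylsilyl)oxy]phenoxy}{4-[(triisopropylsilyl)oxy]phenyl}methyl 2,2-dimethylpropanoate (both epimers at the acetal carbon)
Conditions: NaH (1.05 equiv), THF, 0 °C; then 10, −40 → 0 °C; chromatography on Et3N-deactivated silica
Reagents that add atoms: none
Why: O-Alkylation of the sodium phenoxide by the readily ionised α-chloro ester (acyloxyalkyl ether formation, Williamson type) should give the mixed acetal, the hindered pivaloyl carbonyl resisting acyl transfer and the epimeric acetal centre being of no consequence.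

**Step 8**
Reactants: 11 {4-[(1E,3S)-3,7-dimethylocta-1,6-dien-1-yl]-3,5-bis[(triisopropylsilyl)oxy]phenoxy}{4-[(triisopropylsilyl)oxy]phenyl}methyl 2,2-dimethylpropanoate; 12 1,1-diethoxyethene (3 equiv, slow addition)
Product: 14 (2S)-6-[(1E,3S)-3,7-dimethylocta-1,6-dien-1-yl]-5,7-bis[(triisopropylsilyl)oxy]-2-{4-[(triisopropylsilyl)oxy]phenyl}-2,3-dihydro-4H-chromen-4-one, via flavanone diethyl ketal 13 (not isolated)
Conditions: (R)-3,3'-bis(2,4,6-triisopropylphenyl)-1,1'-binaphthyl-2,2'-diyl N-(trifluoromethylsulfonyl)phosphoramide (10 mol %), toluene, −78 → −40 °C; then aq. citric acid, THF, 0 °C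
Reagents that add atoms: water, O (carbonyl oxygen, on hydrolysis of the ketal)
Why: Proposed new method: the chiral acid protonates the pivalate of 11 and expels pivalic acid (the carboxylate, not the aryloxide, is the better leaving group and would leave the poorer cation), giving an O-aryl oxocarbenium ion paired with the chiral phosphoramide anion; this cationic 2-oxadiene (C-2=O-1 with C-8a=C-4a of ring A) is attacked at C-2 by the CH2 terminus of ketene acetal 12, the resulting dialkoxycarbenium ion at C-4 is captured by C-4a, and loss of the ring proton returns the acid and leaves ketal 13, which is hydrolysed to ketone 14 on work-up. The closest known reaction types are the Lewis-acid-promoted oxa-Povarov annulation of aryloxycarbenium ions with alkenes, the chiral-phosphoric-acid-catalysed Povarov reaction of N-aryl imines with electron-rich alkenes, and enantioselective additions of ketene acetals to oxocarbenium ion pairs; new here are the ketene acetal as two-carbon partner (ketone oxidation level at C-4) and the control of an O-aryl oxocarbenium ion by a chiral anion. Ring C is closed in a stepwise polar [4+2] mode, the intermolecular C-2–C-3 bond first and then a 6-exo-trig Friedel–Crafts attack of C-4a on the carbenium carbon, which is the only irreversible exit because capture of that cation by carboxylate or loss of its α-proton is reversed by the acid. C-2 is the only new stereocentre and is set in the first bond formation by the chiral counter-anion, which blocks one face of the planar oxocarbenium ion (catalyst control, the remote C-3'' centre exerts none), and it is not endangered afterwards because no base is present. The step needs chemoselectivity for the ketene acetal over the side-chain alkenes and over the arene of a second molecule, secured by its far higher nucleophilicity and its excess (which also buffers stray protons), and it needs no regiocontrol, because the 4-alkenyl-3,5-disilyloxyphenoxy ring has a local mirror plane through O-1 and C-6, so that both ortho carbons are the same and either closure gives the 6-substituted flavanone.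

**Step 9**
Reactants: 14 (2S)-6-[(1E,3S)-3,7-dimethylocta-1,6-dien-1-yl]-5,7-bis[(triisopropylsilyl)oxy]-2-{4-[(triisopropylsilyl)oxy]phenyl}-2,3-dihydro-4H-chromen-4-one
Product: 15 (2S)-6-[(1E,3S)-3,7-dimethylocta-1,6-dien-1-yl]-5,7-dihydroxy-2-(4-hydroxyphenyl)-2,3-dihydro-4H-chromen-4-one
Conditions: TBAF (3.5 equiv), AcOH (4 equiv), THF, 0 °C → rt
Reagents that add atoms: none
Why: Fluoride cleavage of the three aryl silyl ethers, buffered with acetic acid, should leave no persistent phenoxide that could open ring C (retro-oxa-Michael) and racemise C-2, and it avoids the strong acid that would cyclise the ortho-hydroxystyrene onto the trisubstituted alkene.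

**Compound list**

1 | 2-bromobenzene-1,3-diol (2-bromoresorcinol) | Oc1cccc(O)c1Br | starting material
2 | 2-bromo-1,3-bis[(triisopropylsilyl)oxy]benzene | CC(C)[Si](Oc1cccc(O[Si](C(C)C)(C(C)C)C(C)C)c1Br)(C(C)C)C(C)C | intermediate
3 | 2-{4-bromo-3,5-bis[(triisopropylsilyl)oxy]phenyl}-4,4,5,5-tetramethyl-1,3,2-dioxaborolane (formed in the flask, not isolated) | CC(C)[Si](Oc1cc(B2OC(C)(C)C(C)(C)O2)cc(O[Si](C(C)C)(C(C)C)C(C)C)c1Br)(C(C)C)C(C)C | intermediate
4 | 4-bromo-3,5-bis[(triisopropylsilyl)oxy]phenol | CC(C)[Si](Oc1cc(O)cc(O[Si](C(C)C)(C(C)C)C(C)C)c1Br)(C(C)C)C(C)C | intermediate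
5 | (3S)-3,7-dimethyloct-6-enal ((S)-citronellal) | CC(C)=CCC[C@H](C)CC=O | starting material
6 | N'-[(1E,3S)-3,7-dimethyloct-6-en-1-ylidene]-4-methylbenzenesulfonohydrazide | CC(C)=CCC[C@H](C)C/C=N/NS(=O)(=O)c1ccc(C)cc1 | intermediate
7 | 4-[(1E,3S)-3,7-dimethylocta-1,6-dien-1-yl]-3,5-bis[(triisopropylsilyl)oxy]phenol | CC(C)=CCC[C@H](C)/C=C/c1c(O[Si](C(C)C)(C(C)C)C(C)C)cc(O)cc1O[Si](C(C)C)(C(C)C)C(C)C | intermediate
8 | 4-hydroxybenzaldehyde | O=Cc1ccc(O)cc1 | starting material
9 | 4-[(triisopropylsilyl)oxy]benzaldehyde | CC(C)[Si](Oc1ccc(C=O)cc1)(C(C)C)C(C)C | intermediate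
10 | chloro{4-[(triisopropylsilyl)oxy]phenyl}methyl 2,2-dimethylpropanoate (racemic) | CC(C)[Si](Oc1ccc(C(Cl)OC(=O)C(C)(C)C)cc1)(C(C)C)C(C)C | intermediate
11 | {4-[(1E,3S)-3,7-dimethylocta-1,6-dien-1-yl]-3,5-bis[(triisopropylsilyl)oxy]phenoxy}{4-[(triisopropylsilyl)oxy]phenyl}methyl 2,2-dimethylpropanoate (both epimers at the acetal carbon) | CC(C)=CCC[C@H](C)/C=C/c1c(O[Si](C(C)C)(C(C)C)C(C)C)cc(OC(OC(=O)C(C)(C)C)c2ccc(O[Si](C(C)C)(C(C)C)C(C)C)cc2)cc1O[Si](C(C)C)(C(C)C)C(C)C | intermediate
12 | 1,1-diethoxyethene (ketene diethyl acetal) | C=C(OCC)OCC | starting material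
13 | (2S)-4,4-diethoxy-6-[(1E,3S)-3,7-dimethylocta-1,6-dien-1-yl]-5,7-bis[(triisopropylsilyl)oxy]-2-{4-[(triisopropylsilyl)oxy]phenyl}-3,4-dihydro-2H-chromene (formed in the flask, not isolated) | CC(C)=CCC[C@H](C)/C=C/c1c(O[Si](C(C)C)(C(C)C)C(C)C)cc2c(c1O[Si](C(C)C)(C(C)C)C(C)C)C(OCC)(OCC)C[C@@H](c1ccc(O[Si](C(C)C)(C(C)C)C(C)C)cc1)O2 | intermediate
14 | (2S)-6-[(1E,3S)-3,7-dimethylocta-1,6-dien-1-yl]-5,7-bis[(triisopropylsilyl)oxy]-2-{4-[(triisopropylsilyl)oxy]phenyl}-2,3-dihydro-4H-chromen-4-one | CC(C)=CCC[C@H](C)/C=C/c1c(O[Si](C(C)C)(C(C)C)C(C)C)cc2c(c1O[Si](C(C)C)(C(C)C)C(C)C)C(=O)C[C@@H](c1ccc(O[Si](C(C)C)(C(C)C)C(C)C)cc1)O2 | intermediate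
15 | (2S)-6-[(1E,3S)-3,7-dimethylocta-1,6-dien-1-yl]-5,7-dihydroxy-2-(4-hydroxyphenyl)-2,3-dihydro-4H-chromen-4-one | CC(C)=CCC[C@H](C)/C=C/c1c(O)cc2c(c1O)C(=O)C[C@@H](c1ccc(O)cc1)O2 | target

**Step count and risks**

Total steps: 9. Longest linear sequence: 6 steps (steps 1, 2, 4, 7, 8, 9).

Steps most likely to fail:

1. Step 8. Possible failures are insufficient facial discrimination within the ion pair (low enantiomeric purity at C-2), diversion of the dialkoxycarbenium ion by ethyl transfer to an open-chain ester instead of closure at the silyloxy-flanked ortho carbon, and acid-triggered reaction of the side-chain styrene. The fallback sets out from 9 and 7 and returns at 14, with C-2 set by a catalytic reduction and transferred by inversion. Aldehyde 9 is homologated with ethyl diazoacetate (SnCl2 cat., CH2Cl2; Roskamp reaction) to ethyl 3-oxo-3-{4-[(triisopropylsilyl)oxy]phenyl}propanoate F1. Asymmetric transfer hydrogenation (RuCl(p-cymene)[(R,R)-TsDPEN], HCO2H/Et3N), whose sense is expected from the acetophenone model, should give ethyl (3R)-3-hydroxy-3-{4-[(triisopropylsilyl)oxy]phenyl}propanoate F2. Mitsunobu etherification of phenol 7 with F2 (PPh3, DIAD, toluene, 0 °C) inverts the carbinol centre and gives ethyl (3S)-3-{4-[(1E,3S)-3,7-dimethylocta-1,6-dien-1-yl]-3,5-bis[(triisopropylsilyl)oxy]phenoxy}-3-{4-[(triisopropylsilyl)oxy]phenyl}propanoate F3. The ester is cleaved under neutral conditions (Me3SnOH, 1,2-dichloroethane, 70 °C) to (3S)-3-{4-[(1E,3S)-3,7-dimethylocta-1,6-dien-1-yl]-3,5-bis[(triisopropylsilyl)oxy]phenoxy}-3-{4-[(triisopropylsilyl)oxy]phenyl}propanoic acid F4. Intramolecular Friedel–Crafts acylation through the mixed trifluoroacetic anhydride (TFAA, CH2Cl2, 0 °C) closes ring C at either of the two equivalent ortho carbons and gives 14.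

2. Step 4. Possible failures are slow oxidative addition of zerovalent palladium at the C–Br bond flanked by two silyloxy groups on an electron-rich phenoxide, loss of silyl groups to the alkoxide base at 90 °C, and re-insertion of the palladium hydride that would move the double bond and erode C-3''. The fallback sets out from 5 and 4 and returns at 7, joining the chain by Suzuki–Miyaura coupling under mild base. Aldehyde 5 is converted in one pot (nonafluorobutanesulfonyl fluoride, phosphazene base P2-Et, DMF; enol nonaflate formation then elimination) into (3S)-3,7-dimethyloct-6-en-1-yne F5. Hydroboration with pinacolborane (Cp2Zr(H)Cl cat., CH2Cl2) gives 2-[(1E,3S)-3,7-dimethylocta-1,6-dien-1-yl]-4,4,5,5-tetramethyl-1,3,2-dioxaborolane F6. F6 is coupled with bromophenol 4 (Pd(OAc)2, SPhos, K3PO4, THF/H2O, 40 °C) to give 7.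

3. Step 7. Possible failures are C- instead of O-alkylation of the ambident phloroglucinol-type phenoxide, reversion of 10 to aldehyde and acyl chloride followed by O-pivaloylation of the phenoxide, and hydrolysis of the mixed acetal on silica. The fallback sets out from 9 and 7 and returns at 14, building the acetal carbon by reduction of an ester instead of by alkylation. Aldehyde 9 is oxidised (NaClO2, NaH2PO4, 2-methylbut-2-ene, tBuOH/H2O; Pinnick oxidation) to 4-[(triisopropylsilyl)oxy]benzoic acid F7. Steglich esterification with phenol 7 (DCC, DMAP, CH2Cl2) gives 4-[(1E,3S)-3,7-dimethylocta-1,6-dien-1-yl]-3,5-bis[(triisopropylsilyl)oxy]phenyl 4-[(triisopropylsilyl)oxy]benzoate F8. Reduction with iBu2AlH at −78 °C and acetylation of the aluminium hemiacetal in the same flask (Ac2O, pyridine, DMAP) gives {4-[(1E,3S)-3,7-dimethylocta-1,6-dien-1-yl]-3,5-bis[(triisopropylsilyl)oxy]phenoxy}{4-[(triisopropylsilyl)oxy]phenyl}methyl acetate F9. F9 is taken through step 8 in place of 11, with acetate as the leaving group, to give 14.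

**Further compounds**

F1 | step 8 | ethyl 3-oxo-3-{4-[(triisopropylsilyl)oxy]phenyl}propanoate | CCOC(=O)CC(=O)c1ccc(O[Si](C(C)C)(C(C)C)C(C)C)cc1
F2 | step 8 | ethyl (3R)-3-hydroxy-3-{4-[(triisopropylsilyl)oxy]phenyl}propanoate | CCOC(=O)C[C@@H](O)c1ccc(O[Si](C(C)C)(C(C)C)C(C)C)cc1
F3 | step 8 | ethyl (3S)-3-{4-[(1E,3S)-3,7-dimethylocta-1,6-dien-1-yl]-3,5-bis[(triisopropylsilyl)oxy]phenoxy}-3-{4-[(triisopropylsilyl)oxy]phenyl}propanoate | CC(C)=CCC[C@H](C)/C=C/c1c(O[Si](C(C)C)(C(C)C)C(C)C)cc(O[C@@H](CC(=O)OCC)c2ccc(O[Si](C(C)C)(C(C)C)C(C)C)cc2)cc1O[Si](C(C)C)(C(C)C)C(C)C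
F4 | step 8 | (3S)-3-{4-[(1E,3S)-3,7-dimethylocta-1,6-dien-1-yl]-3,5-bis[(triisopropylsilyl)oxy]phenoxy}-3-{4-[(triisopropylsilyl)oxy]phenyl}propanoic acid | CC(C)=CCC[C@H](C)/C=C/c1c(O[Si](C(C)C)(C(C)C)C(C)C)cc(O[C@@H](CC(=O)O)c2ccc(O[Si](C(C)C)(C(C)C)C(C)C)cc2)cc1O[Si](C(C)C)(C(C)C)C(C)C
F5 | step 4 | (3S)-3,7-dimethyloct-6-en-1-yne | CC(C)=CCC[C@H](C)C#C
F6 | step 4 | 2-[(1E,3S)-3,7-dimethylocta-1,6-dien-1-yl]-4,4,5,5-tetramethyl-1,3,2-dioxaborolane | CC(C)=CCC[C@H](C)/C=C/B1OC(C)(C)C(C)(C)O1
F7 | step 7 | 4-[(triisopropylsilyl)oxy]benzoic acid | CC(C)[Si](Oc1ccc(C(=O)O)cc1)(C(C)C)C(C)C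
F8 | step 7 | 4-[(1E,3S)-3,7-dimethylocta-1,6-dien-1-yl]-3,5-bis[(triisopropylsilyl)oxy]phenyl 4-[(triisopropylsilyl)oxy]benzoate | CC(C)=CCC[C@H](C)/C=C/c1c(O[Si](C(C)C)(C(C)C)C(C)C)cc(OC(=O)c2ccc(O[Si](C(C)C)(C(C)C)C(C)C)cc2)cc1O[Si](C(C)C)(C(C)C)C(C)C
F9 | step 7 | {4-[(1E,3S)-3,7-dimethylocta-1,6-dien-1-yl]-3,5-bis[(triisopropylsilyl)oxy]phenoxy}{4-[(triisopropylsilyl)oxy]phenyl}methyl acetate (both epimers at the acetal carbon) | CC(C)=CCC[C@H](C)/C=C/c1c(O[Si](C(C)C)(C(C)C)C(C)C)cc(OC(OC(C)=O)c2ccc(O[Si](C(C)C)(C(C)C)C(C)C)cc2)cc1O[Si](C(C)C)(C(C)C)C(C)C
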